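**Retrosynthetic overview**
- The target is two identical (R)-8-acyl-5,7-dihydroxy-2,2-dimethylchroman units joined at C6 by a 6-methylheptylidene CH. Both aryl–CH bonds are cut last; the C8 aldehyde is generated in the flask from 5-methylhex-1-ene, CO and H2.
- The monomer is cut at the C8–acyl bond (Friedel–Crafts; (R)-2-methylbutanoic acid supplies both stereocentres) and at the pyran ring (isoprene annulation of benzene-1,3,5-triol).
- Key step: benzene-1,3,5-triol comes from a threefold Baeyer–Villiger 1,2-aryl shift from carbon to oxygen on 1,3,5-triacetylbenzene (stepwise, ionic, through Criegee adducts), which sets the three meta oxygens.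
- 1,3,5-Triacetylbenzene comes from cyclotrimerisation of three molecules of (E)-4-(dimethylamino)but-3-en-2-one with loss of three molecules of dimethylamine.
- Ring order: benzene ring (step 1), its three C–O bonds (step 2), pyran ring (step 3); the second benzene/pyran pair enters as a second copy of the monomer in step 5.

Assumption: (R)-2-methylbutanoic acid (≥98% ee) and the other starting materials are bought, and one step is one operation ending in an isolated compound.

**Step 1**
Reactants: 1 (E)-4-(dimethylamino)but-3-en-2-one
Product: 2 1,3,5-triacetylbenzene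
Conditions: AcOH–pyridine (4:1), reflux
Reagents that add atoms: (E)-4-(dimethylamino)but-3-en-2-one (two further molecules of 1), CC(=O)/C=C/N(C)C.CC(=O)/C=C/N(C)C
Why: Acid-mediated cyclotrimerisation of an enaminone (three molecules of 1 per molecule of 2; conjugate addition–amine elimination, ring closure and aromatisation with loss of three Me2NH in all) is an established route to 1,3,5-triacylbenzenes and builds the benzene ring with three meta carbonyl groups.

**Step 2**
Reactants: 2 1,3,5-triacetylbenzene
Product: 4 benzene-1,3,5-triol (phloroglucinol), via benzene-1,3,5-triyl triacetate 3 (not isolated)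
Conditions: CF3CO3H (4.5 equiv, made in the flask from (CF3CO)2O and urea·H2O2), CH2Cl2, 0 to 40 °C; then evaporate, HCl (cat.), MeOH, 50 °C
Reagents that add atoms: trifluoroperacetic acid, OOC(=O)C(F)(F)F
Why: Threefold Baeyer–Villiger oxidation, in which the aryl group of each Criegee adduct shifts 1,2 from carbon to oxygen in preference to methyl, turns the three acetyl groups into acetoxy groups in the 1,3,5-pattern fixed in step 1, and acidic methanolysis frees the triol without exposing it to base and air.

**Step 3**
Reactants: 4 benzene-1,3,5-triol; 5 isoprene (2-methylbuta-1,3-diene)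
Product: 6 2,2-dimethylchromane-5,7-diol
Conditions: 85% H3PO4, xylene, 30–35 °C; 4 in threefold excess, the surplus recovered by aqueous extraction
Reagents that add atoms: none
Why: Acid-catalysed Friedel–Crafts prenylation followed by Markovnikov hydroalkoxylation through the tertiary cation closes the pyran ring in a pure 1:1 addition, gives a single chroman because all ring positions of 4 are equivalent, and the excess of 4 limits double annulation.

**Step 4**
Reactants: 6 2,2-dimethylchromane-5,7-diol; 7 (R)-2-methylbutanoic acid
Product: 9 (R)-1-(5,7-dihydroxy-2,2-dimethylchroman-8-yl)-2-methylbutan-1-one, via (R)-2-methylbutanoyl chloride 8 (not isolated)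
Conditions: 7, (COCl)2 (1.0 equiv), DMF (cat.), CH2Cl2, 0 to 20 °C; then 6, AlCl3 (3.5 equiv), PhNO2–CH2Cl2, 0 to 20 °C
Reagents that add atoms: none
Why: Friedel–Crafts acylation is expected to favour C8 (para to the 5-OH and flanked by one aluminium-bound phenoxide, whereas C6 lies between two), the minor C6 isomer is removed by chromatography, and the (R)-stereocentre of 7 is carried over unchanged because no base is present and the temperature stays at or below 20 °C.

**Step 5**
Reactants: 9 (R)-1-(5,7-dihydroxy-2,2-dimethylchroman-8-yl)-2-methylbutan-1-one (2 equiv); 10 5-methylhex-1-ene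
Product: 13 (2R,2'R)-1,1'-[(6-methylheptane-1,1-diyl)bis(5,7-dihydroxy-2,2-dimethylchromane-6,8-diyl)]bis(2-methylbutan-1-one) (bridge carbon on C6 of each chroman; ketone on C8), via 6-methylheptanal 11 (not isolated), via benzylic carbinol 12 (not isolated)
Conditions: Rh(acac)(CO)2 (1 mol%), Xantphos (2 mol%), (PhO)2P(O)OH (10 mol%), CO/H2 (1:1, 10 bar), toluene, 80 °C
Reagents that add atoms: carbon monoxide, [C-]#[O+]
Why: Proposed new method: one-pot relay catalysis in which linear hydroformylation of 10 by Rh(acac)(CO)2/Xantphos releases aldehyde 11 at low stationary concentration, diphenyl phosphate activates it for Friedel–Crafts attack by C6 of 9 (the only free ring position), carbinol 12 loses water to a benzylic cation stabilised by the two ortho hydroxy groups and a second molecule of 9 captures it, so both aryl–CH bonds of the bridge form without a new stereocentre (the bridge carbon carries two identical (R)-configured aryl groups) and without touching the ketone stereocentres; the closest known reaction types are tandem hydroformylation/acid-mediated condensations (hydroformylation–Fischer indolisation, hydroformylation–Pictet–Spengler) and the classical aldehyde bridging of acylphloroglucinols, a combination not shown for phloroglucinol-type carbon nucleophiles.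

**Compound list**
1 | (E)-4-(dimethylamino)but-3-en-2-one | CC(=O)/C=C/N(C)C | starting material
2 | 1,3,5-triacetylbenzene | CC(=O)c1cc(C(C)=O)cc(C(C)=O)c1 | intermediate
3 | benzene-1,3,5-triyl triacetate | CC(=O)Oc1cc(OC(C)=O)cc(OC(C)=O)c1 | intermediate
4 | benzene-1,3,5-triol (phloroglucinol) | Oc1cc(O)cc(O)c1 | intermediate
5 | isoprene (2-methylbuta-1,3-diene) | C=CC(C)=C | starting material
6 | 2,2-dimethylchromane-5,7-diol | CC1(C)CCc2c(O)cc(O)cc2O1 | intermediate
7 | (R)-2-methylbutanoic acid | CC[C@@H](C)C(=O)O | starting material
8 | (R)-2-methylbutanoyl chloride | CC[C@@H](C)C(=O)Cl | intermediate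
9 | (R)-1-(5,7-dihydroxy-2,2-dimethylchroman-8-yl)-2-methylbutan-1-one | CC[C@@H](C)C(=O)c1c(O)cc(O)c2c1OC(C)(C)CC2 | intermediate
10 | 5-methylhex-1-ene | C=CCCC(C)C | starting material
11 | 6-methylheptanal | CC(C)CCCCC=O | intermediate
12 | (R)-1-[5,7-dihydroxy-6-(1-hydroxy-6-methylheptyl)-2,2-dimethylchroman-8-yl]-2-methylbutan-1-one (both epimers at the carbinol carbon) | CC[C@@H](C)C(=O)c1c(O)c(C(O)CCCCC(C)C)c(O)c2c1OC(C)(C)CC2 | intermediate
13 | (2R,2'R)-1,1'-[(6-methylheptane-1,1-diyl)bis(5,7-dihydroxy-2,2-dimethylchromane-6,8-diyl)]bis(2-methylbutan-1-one), CNP0324275.1 | CC[C@@H](C)C(=O)c1c(O)c(C(CCCCC(C)C)c2c(O)c3c(c(C(=O)[C@H](C)CC)c2O)OC(C)(C)CC3)c(O)c2c1OC(C)(C)CC2 | target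

**Totals**
Total step count: 5. Longest linear sequence: 5 steps (1 → 2 → 4 → 6 → 9 → 13).

**Steps most likely to fail**

Step 2 (threefold Baeyer–Villiger). The migrating aryl group is electron-poor at every stage, so the oxidation may stall at the mono- or diacetate, methyl migration may compete, and the peracid may hydroxylate the ring. The fallback sets out from 2 and comes back at 4. Compound 2 is converted with NH2OH·HCl and NaOAc in EtOH into 1,3,5-triacetylbenzene tris-(E)-oxime F1. Beckmann rearrangement in polyphosphoric acid at 110 °C, where the aryl group anti to the oxime OH shifts from carbon to nitrogen whatever its electron demand, gives N,N',N''-(benzene-1,3,5-triyl)triacetamide F2. Boiling aqueous HCl removes the acetyl groups and hydrolyses the resulting benzene-1,3,5-triamine F3 (not isolated) to 4.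

Step 4 (C8 acylation with retention). The C8/C6 ratio may be poor, and the aluminium-bound ketone may partly racemise. The fallback sets out from 6 (and uses 8) and comes back at 9. Both phenols of 6 are silylated (iPr3SiCl, imidazole, DMF) to give 5,7-bis(triisopropylsilyloxy)-2,2-dimethylchromane F4, in which C6 is buried between two silyl ethers. Acylation with 8 in hexafluoropropan-2-ol at 20 °C without a Lewis acid (known solvent-promoted Friedel–Crafts acylation) is then expected to reach only C8 and gives (R)-1-[5,7-bis(triisopropylsilyloxy)-2,2-dimethylchroman-8-yl]-2-methylbutan-1-one F5. Bu4NF/AcOH in THF removes both silyl groups to give 9.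

Step 5 (proposed relay hydroformylation/double arylation). The chelating hydroxy ketone 9 may slow the catalyst formed from Rh(acac)(CO)2 and Xantphos, 11 may undergo aldol condensation, the intermediate cation may be reduced, or the second arylation may lag. The fallback uses known chemistry only, sets out from 9 and comes back at 13. Aldehyde 11 is made separately without syngas: purchased 1-bromo-5-methylhexane F6 is converted with Mg in THF into (5-methylhexyl)magnesium bromide F7, which is formylated with DMF (Bouveault reaction, aqueous HCl work-up) and distilled. Pure 11 is then condensed with two equivalents of 9 under the classical conditions for alkylidene-bridged acylphloroglucinols (TsOH cat., toluene, 60 °C), again passing through 12.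

**Further compounds**
F1 | step 2 | 1,3,5-triacetylbenzene tris-(E)-oxime | C/C(=N\O)c1cc(/C(C)=N/O)cc(/C(C)=N/O)c1
F2 | step 2 | N,N',N''-(benzene-1,3,5-triyl)triacetamide | CC(=O)Nc1cc(NC(C)=O)cc(NC(C)=O)c1
F3 | step 2 | benzene-1,3,5-triamine | Nc1cc(N)cc(N)c1
F4 | step 4 | 5,7-bis(triisopropylsilyloxy)-2,2-dimethylchromane | CC1(C)CCc2c(O[Si](C(C)C)(C(C)C)C(C)C)cc(O[Si](C(C)C)(C(C)C)C(C)C)cc2O1
F5 | step 4 | (R)-1-[5,7-bis(triisopropylsilyloxy)-2,2-dimethylchroman-8-yl]-2-methylbutan-1-one | CC[C@@H](C)C(=O)c1c(O[Si](C(C)C)(C(C)C)C(C)C)cc(O[Si](C(C)C)(C(C)C)C(C)C)c2c1OC(C)(C)CC2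
F6 | step 5 | 1-bromo-5-methylhexane (purchased) | CC(C)CCCCBr
F7 | step 5 | (5-methylhexyl)magnesium bromide | CC(C)CCCC[Mg]Br
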